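**Plan**
- Retrosynthesis: the 1-hydroxyl goes back to a C1=C2 enone; the lactone C10–O bond and the C4–C5 bond are cut together (oxidative radical cyclisation of a β-keto ester chain onto a C5=C10 alkene), then C1–C2 and C1–C10.
- Ring B is then re-expanded: C6–C8 is cut and C7 returned to the ring as the ketone of a 6-diazo-7-oxocyclohexane; ring D is cut at C13–C16, and the decalin at C8–C14, C9=C11 (Robinson annulation) and C8–C15 (propargylation).
- Forward order of rings: six-membered ring B with ring C (annulation), ring D (gold-catalysed cyclisation), five-membered ring B (Wolff contraction), ring A together with the lactone (trivalent manganese), then C1 oxygenation and deprotection.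
- Stereochemistry: C8 from L-proline; C13 from the C15 tether; H-9 by hydride delivery anti to the C15–C16 bridge; C12 by a bulky hydride; C6 by kinetic enol protonation in the Wolff step; C4, C5 and C10 by α-face annulation opposite the C7 ester; C1 by addition opposite the lactone bridge.

Key step: step 14

Remark: gibberellane numbering is used for every compound (ring A: C1–C5, C10; ring B: C5, C6, C8, C9, C10 with C7 the carboxyl carbon on C6; ring C: C8, C9, C11–C14; ring D: C8, C13–C16; C17 exocyclic methylene, C18 methyl on C4, C19 lactone carbonyl). The SMILES is read literally: the lactone oxygen on C10, H-9, H-6 and the 12-hydroxyl are on one face (α); H-5, the C7 carboxyl, C15 and the 1-hydroxyl are on the other (β); ring B is therefore trans-fused to ring C. The 10β configuration drawn for compounds 11–21 is the expected one and is erased at step 16.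

**Step 1**
Reactants: 1 cyclohexane-1,3-dione; 2 propargyl bromide
Product: 3 2-(prop-2-yn-1-yl)cyclohexane-1,3-dione
Conditions: KOH, H2O, 0 °C to 50 °C
Reagents that add atoms: none
Why: Enolate C-alkylation of the 1,3-dione in water, where hydrogen bonding to oxygen favours attack through carbon on the reactive propargylic bromide.

**Step 2**
Reactants: 3 2-(prop-2-yn-1-yl)cyclohexane-1,3-dione; 4 methyl vinyl ketone
Product: 5 2-(3-oxobutyl)-2-(prop-2-yn-1-yl)cyclohexane-1,3-dione
Conditions: Et3N (cat.), EtOAc, rt
Reagents that add atoms: none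
Why: Amine-catalysed Michael addition of the acidic 2-substituted dione to the enone, which creates the quaternary carbon that becomes C8.

**Step 3**
Reactants: 5 2-(3-oxobutyl)-2-(prop-2-yn-1-yl)cyclohexane-1,3-dione
Product: 6 (8aR)-8a-(prop-2-yn-1-yl)-3,4,8,8a-tetrahydronaphthalene-1,6(2H,7H)-dione
Conditions: L-proline (cat.), DMSO, rt
Reagents that add atoms: none
Why: Hajos–Parrish–Eder–Sauer–Wiechert reaction, in which the proline enamine of the side-chain ketone attacks one of the two enantiotopic ring carbonyls under direction by the carboxylic acid and the ketol dehydrates; this should set C8 in the same spatial sense as the (S)-methyl series (R here by a priority change), and the enantiomeric purity can be raised by recrystallisation.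

**Step 4**
Reactants: 6 (8aR)-8a-(prop-2-yn-1-yl)-3,4,8,8a-tetrahydronaphthalene-1,6(2H,7H)-dione
Product: 7 C7 ethylene ketal of 6
Conditions: HOCH2CH2OH, TsOH·H2O (cat.), 4 Å molecular sieves, rt
Reagents that add atoms: ethylene glycol, OCCO
Why: Chemoselective acid-catalysed ketalisation, since the saturated C7 ketone is more electrophilic than the conjugated C12 ketone and is the only one masked.

**Step 5**
Reactants: 7 C7 ethylene ketal of 6
Product: 8 cross-conjugated tert-butyldimethylsilyl dienol ether (C12–OSi, C12=C13, C9=C11)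
Conditions: LiN(i-Pr)2, THF, −78 °C; then TBSCl, DMPU, −78 °C to rt
Reagents that add atoms: tert-butyldimethylsilyl chloride, CC(C)(C)[Si](C)(C)Cl
Why: Kinetic deprotonation of the enone at the α′ carbon C13 followed by O-silylation (silyl enol ether formation), with C7 masked so that no other enolate can form.

**Step 6**
Reactants: 8 cross-conjugated tert-butyldimethylsilyl dienol ether
Product: 9 B/C/D tricyclic enone ketal (C13–C16 bond, C16=C17 methylene, C12 ketone, C9=C11, C7 dioxolane)
Conditions: Ph3PAuCl (cat.), AgOTf (cat.), CH2Cl2/MeOH 10:1, rt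
Reagents that add atoms: none
Why: Conia-ene-type 5-exo-dig carbocyclisation in which the cationic monovalent gold complex activates the alkyne, the enol ether carbon C13 attacks C16 and methanol removes the silyl group and protonates the vinyl–gold bond; C13 can only be formed on the face that carries the C15 tether.

**Step 7**
Reactants: 9 B/C/D tricyclic enone ketal
Product: 11 10β-hydroxy enone ketal, via trimethylsilyl dienol ether 10 (not isolated)
Conditions: KN(SiMe3)2, Me3SiCl, THF, −78 °C; crude 10, dimethyldioxirane, acetone/CH2Cl2, −78 °C; aq. citric acid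
Reagents that add atoms: dimethyldioxirane, CC1(C)OO1
Why: Vinylogous Rubottom oxidation: with C13 now a bridgehead the enone can only be deprotonated at C10, and the electron-rich C9=C10 bond of the extended dienol ether is epoxidised much faster than the C16=C17 alkene; axial attack syn to C15 is expected to give the 10β-alcohol.

**Step 8**
Reactants: 11 10β-hydroxy enone ketal
Product: 12 10β-(tert-butyldimethylsilyloxy) enone ketal
Conditions: TBSOTf, 2,6-lutidine, CH2Cl2, −78 °C
Reagents that add atoms: tert-butyldimethylsilyl trifluoromethanesulfonate, CC(C)(C)[Si](C)(C)OS(=O)(=O)C(F)(F)F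
Why: Silylation of the secondary alcohol with the silyl triflate at low temperature, which leaves the dioxolane intact.

**Step 9**
Reactants: 12 10β-(tert-butyldimethylsilyloxy) enone ketal
Product: 13 9α-H saturated 12-ketone ketal (six-membered ring B trans-fused to ring C)
Conditions: Cu(OAc)2·H2O (cat.), 1,2-bis(diphenylphosphino)benzene (cat.), MeSiH(OEt)2, t-BuOH, toluene, rt
Reagents that add atoms: none
Why: Copper hydride conjugate reduction in which the phosphine-ligated CuH delivers hydride to C9 from the α face, the side of the one-carbon C14 bridge and away from the C15–C16 bridge and the axial 10β-silyloxy group, and tert-butanol protonates the copper enolate; the isolated alkene, ketal and silyl ether are inert.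

**Step 10**
Reactants: 13 9α-H saturated 12-ketone ketal
Product: 14 12α-alcohol (hydroxyl axial, anti to the C15–C16 bridge)
Conditions: LiBH(s-Bu)3, THF, −78 °C
Reagents that add atoms: none
Why: Substrate-controlled ketone reduction in which the bulky borohydride should approach the chair ring C ketone along the equatorial trajectory past sp2 C16, avoiding the axial H-9 and H-14, and so give the axial 12α-alcohol.

**Step 11**
Reactants: 14 12α-alcohol
Product: 15 12α-triisopropylsilyl ether
Conditions: i-Pr3SiOTf, 2,6-lutidine, CH2Cl2, 0 °C to rt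
Reagents that add atoms: triisopropylsilyl trifluoromethanesulfonate, CC(C)[Si](OS(=O)(=O)C(F)(F)F)(C(C)C)C(C)C
Why: Silyl triflate silylation of the hindered axial alcohol, the triisopropylsilyl group being chosen because it outlasts the later selective removal of the C10 silyl ether.

**Step 12**
Reactants: 15 12α-triisopropylsilyl ether
Product: 16 C7 ketone (10β-OTBS, 12α-OTIPS)
Conditions: PPTS, acetone/H2O, 55 °C
Reagents that add atoms: water, O
Why: Acid-catalysed hydrolysis of the dioxolane under conditions mild enough for both secondary silyl ethers and the exocyclic alkene.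

**Step 13**
Reactants: 16 C7 ketone
Product: 18 6-diazo 7-ketone, via 6-trifluoroacetyl ketone 17 (not isolated)
Conditions: LiN(SiMe3)2, THF, −78 °C, CF3CO2CH2CF3; crude 17, MsN3, Et3N, H2O, MeCN, rt
Reagents that add atoms: methanesulfonyl azide, CS(=O)(=O)N=[N+]=[N-]
Why: Detrifluoroacetylative (Regitz-type) diazo transfer: the enolate can only form at C6 because C8 is quaternary, its trifluoroacetyl derivative accepts the diazo group from the sulfonyl azide and the activating acyl group leaves on the sulfonamide.

**Step 14**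
Reactants: 18 6-diazo 7-ketone
Product: 20 ring-contracted 2-(trimethylsilyl)ethyl ester (6β-ester), via ketene 19 (not isolated)
Conditions: hν (λ > 300 nm, Pyrex), Me3SiCH2CH2OH, THF, 0 °C to rt
Reagents that add atoms: 2-(trimethylsilyl)ethanol, C[Si](C)(C)CCO
Why: Photochemical Wolff rearrangement: excitation of the s-cis-locked cyclic diazo ketone expels N2 with 1,2-shift of quaternary C8 from C7 to C6, giving ketene 19, which the alcohol traps as the ester. The closest known reaction type is the photochemical ring contraction of cyclic 2-diazo ketones to cycloalkanecarboxylates. Ring B is formed by ring contraction, not by a cyclisation: the six-membered C5–C6–C7–C8–C9–C10 ring becomes the five-membered C5–C6–C8–C9–C10 ring through the new C6–C8 bond, with C7 extruded as the exocyclic ester carbon. C8 migrates with retention, so C8, C9 and C13 are untouched; the new centre C6 is set when the ester enol is protonated from the α face, opposite the pseudo-axial C15 methylene on C8 and the 10β-silyloxy group, which places the ester β. The step needs rearrangement to win over carbene addition to the C16=C17 alkene and over O–H insertion; metal-free irradiation of a diazo ketone held s-cis in a ring secures this, and only C8 can migrate because it is the only other substituent on the carbonyl carbon.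

**Step 15**
Reactants: 20 ring-contracted 2-(trimethylsilyl)ethyl ester
Product: 21 10β-alcohol
Conditions: HF·pyridine, pyridine, THF, 0 °C to rt
Reagents that add atoms: none
Why: Selective desilylation, the tert-butyldimethylsilyl ether on the cyclopentane being cleaved much faster than the triisopropylsilyl ether at C12, while the silylethyl ester is untouched.

**Step 16**
Reactants: 21 10β-alcohol
Product: 22 10-ketone
Conditions: Dess–Martin periodinane, NaHCO3, CH2Cl2, 0 °C to rt
Reagents that add atoms: none
Why: Dess–Martin oxidation under buffered, non-basic conditions, chosen so that the now epimerisable C9 of the trans-hydrindanone is not equilibrated.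

**Step 17**
Reactants: 22 10-ketone
Product: 23 C5=C10 enol triflate
Conditions: KN(SiMe3)2, THF, −78 °C; then N-(5-chloro-2-pyridyl)bis(trifluoromethanesulfonimide), −78 °C
Reagents that add atoms: N-(5-chloro-2-pyridyl)bis(trifluoromethanesulfonimide), O=S(=O)(N(c1ccc(Cl)cn1)S(=O)(=O)C(F)(F)F)C(F)(F)F
Why: Kinetic enolate triflation: the hindered amide base removes a proton from the C5 methylene and not the ring-fusion C9–H, and O-sulfonylation at −78 °C fixes the C5=C10 regiochemistry and removes the risk of C9 epimerisation.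

**Step 18**
Reactants: 23 C5=C10 enol triflate; 24 (tributylstannyl)methanol
Product: 25 allylic alcohol (C1 hydroxymethyl on C10)
Conditions: Pd(PPh3)4 (cat.), LiCl, 1,4-dioxane, 95 °C
Reagents that add atoms: none
Why: Stille cross-coupling: oxidative addition of zerovalent palladium to the enol triflate, chloride-assisted transfer of the hydroxymethyl group from tin and reductive elimination install C1.

**Step 19**
Reactants: 25 allylic alcohol
Product: 26 allylic bromide
Conditions: CBr4, PPh3, CH2Cl2, 0 °C
Reagents that add atoms: carbon tetrabromide, BrC(Br)(Br)Br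
Why: Appel reaction, converting the primary allylic alcohol into the bromide under neutral conditions.

**Step 20**
Reactants: 26 allylic bromide; 27 methyl 2-methyl-3-oxobutanoate
Product: 29 β-keto ester (C1–C4 chain on C10), via acetoacetate dianion 28 (not isolated)
Conditions: 27, NaH, THF, 0 °C, then n-BuLi, 0 °C; then 26, 0 °C
Reagents that add atoms: none
Why: γ-Alkylation of an acetoacetate dianion: the more basic terminal carbon (C2) displaces the primary allylic bromide by SN2 and joins C1 to C2; should C6–H be deprotonated in passing, kinetic reprotonation from the α face should return the same ester configuration.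

**Step 21**
Reactants: 29 β-keto ester
Product: 30 pentacyclic 3-oxo 19,10-lactone
Conditions: Mn(OAc)3·2H2O, degassed AcOH, 50 °C, high dilution
Reagents that add atoms: none
Why: Oxidative free-radical cyclisation with trivalent manganese: Mn(OAc)3 oxidises the α-methyl β-keto ester to the C4 radical, which closes 6-endo onto C5 from the α face (opposite the C7 ester and C11); the tertiary C10 radical is oxidised to the cation, which the axial ester carbonyl captures on the same face with loss of its methyl group as methyl acetate, so that C4, C5 and C10 are set together and only the cis-bridged γ-lactone can form.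

**Step 22**
Reactants: 30 pentacyclic 3-oxo 19,10-lactone
Product: 32 1-en-3-one lactone, via trimethylsilyl enol ether 31 (not isolated)
Conditions: Me3SiOTf, Et3N, CH2Cl2, 0 °C; crude 31, Pd(OAc)2, MeCN, rt
Reagents that add atoms: none
Why: Saegusa–Ito oxidation: the ketone can enolise only towards C2 because C4 is quaternary, and divalent palladium converts the silyl enol ether into the C1=C2 enone by β-hydride elimination.

**Step 23**
Reactants: 32 1-en-3-one lactone
Product: 34 1β-hydroxy 3-ketone, via 1β-boryl ketone 33 (not isolated)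
Conditions: CuCl (cat.), bis[2-(diphenylphosphino)phenyl] ether (cat.), NaOt-Bu (cat.), B2pin2, MeOH, THF, rt; then NaBO3·4H2O, THF/H2O, rt
Reagents that add atoms: sodium perborate tetrahydrate, O[B-]1(O)OO[B-](O)(O)OO1.[Na+].[Na+]
Why: Copper-catalysed conjugate borylation followed by oxidation: the boryl–copper species adds to C1 from the β face, opposite the lactone bridge that covers the α face of ring A, and perborate replaces boron by hydroxyl with retention to give the 1β-alcohol.

**Step 24**
Reactants: 34 1β-hydroxy 3-ketone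
Product: 35 CNP0259985.3 (target)
Conditions: Bu4NF, AcOH, THF, rt to 40 °C
Reagents that add atoms: none
Why: Fluoride-mediated global deprotection: fluoride cleaves the triisopropylsilyl ether and fragments the 2-(trimethylsilyl)ethyl ester to the acid, ethylene and fluorotrimethylsilane, while the acetic acid buffer protects the β-hydroxy ketone and the β-keto lactone from base.

**Compound list**

1 | cyclohexane-1,3-dione | O=C1CCCC(=O)C1 | starting material
2 | propargyl bromide (3-bromoprop-1-yne) | C#CCBr | starting material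
3 | 2-(prop-2-yn-1-yl)cyclohexane-1,3-dione | C#CCC1C(=O)CCCC1=O | intermediate
4 | methyl vinyl ketone (but-3-en-2-one) | CC(=O)C=C | starting material
5 | 2-(3-oxobutyl)-2-(prop-2-yn-1-yl)cyclohexane-1,3-dione | C#CCC1(CCC(C)=O)C(=O)CCCC1=O | intermediate
6 | (8aR)-8a-(prop-2-yn-1-yl)-3,4,8,8a-tetrahydronaphthalene-1,6(2H,7H)-dione (C8 quaternary, C7 saturated ketone, C12 enone) | C#CC[C@]12CCC(=O)C=C1CCCC2=O | intermediate
7 | 6 with the C7 ketone as its 1,3-dioxolane | C#CC[C@]12CCC(=O)C=C1CCCC23OCCO3 | intermediate
8 | cross-conjugated tert-butyldimethylsilyl dienol ether of 7 (C12–OSi, C12=C13, C9=C11) | C#CC[C@]12CC=C(O[Si](C)(C)C(C)(C)C)C=C1CCCC23OCCO3 | intermediate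
9 | B/C/D tricyclic enone ketal: ring D closed by C13–C16 on the C15 face, C16=C17 methylene, C12 ketone, C9=C11, C7 dioxolane | C=C1C[C@]23C[C@H]1C(=O)C=C2CCCC34OCCO4 | intermediate
10 | extended trimethylsilyl dienol ether of 9 (C12–OSiMe3, C11=C12, C9=C10) | C=C1C[C@]23C[C@H]1C(O[Si](C)(C)C)=CC2=CCCC34OCCO4 | intermediate
11 | 10β-hydroxy derivative of 9 (hydroxyl syn to C15) | C=C1C[C@]23C[C@H]1C(=O)C=C2[C@H](O)CCC34OCCO4 | intermediate
12 | 10β-tert-butyldimethylsilyl ether of 11 | C=C1C[C@]23C[C@H]1C(=O)C=C2[C@H](O[Si](C)(C)C(C)(C)C)CCC34OCCO4 | intermediate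
13 | 9α-H saturated 12-ketone, six-membered ring B trans-fused to ring C, 10β-OTBS, C7 dioxolane | C=C1C[C@]23C[C@H]1C(=O)C[C@@H]2[C@H](O[Si](C)(C)C(C)(C)C)CCC34OCCO4 | intermediate
14 | 12α-alcohol of 13 (hydroxyl axial, anti to the C15–C16 bridge) | C=C1C[C@]23C[C@H]1[C@@H](O)C[C@@H]2[C@H](O[Si](C)(C)C(C)(C)C)CCC34OCCO4 | intermediate
15 | 12α-triisopropylsilyl ether of 14 | C=C1C[C@]23C[C@H]1[C@@H](O[Si](C(C)C)(C(C)C)C(C)C)C[C@@H]2[C@H](O[Si](C)(C)C(C)(C)C)CCC34OCCO4 | intermediate
16 | C7 ketone with six-membered ring B (10β-OTBS, 12α-OTIPS, 9α-H) | C=C1C[C@]23C[C@H]1[C@@H](O[Si](C(C)C)(C(C)C)C(C)C)C[C@@H]2[C@H](O[Si](C)(C)C(C)(C)C)CCC3=O | intermediate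
17 | 6-trifluoroacetyl derivative of 16 | C=C1C[C@]23C[C@H]1[C@@H](O[Si](C(C)C)(C(C)C)C(C)C)C[C@@H]2[C@H](O[Si](C)(C)C(C)(C)C)CC(C(=O)C(F)(F)F)C3=O | intermediate
18 | 6-diazo 7-ketone with six-membered ring B | C=C1C[C@]23C[C@H]1[C@@H](O[Si](C(C)C)(C(C)C)C(C)C)C[C@@H]2[C@H](O[Si](C)(C)C(C)(C)C)CC(=[N+]=[N-])C3=O | intermediate
19 | ring-contracted ketene (five-membered ring B, C6=C7=O) | C=C1C[C@]23C[C@H]1[C@@H](O[Si](C(C)C)(C(C)C)C(C)C)C[C@@H]2[C@H](O[Si](C)(C)C(C)(C)C)CC3=C=O | intermediate
20 | ring-contracted B/C/D 2-(trimethylsilyl)ethyl 7-ester: 6β-ester (H-6 α), 9α-H, 10β-OTBS, 12α-OTIPS | C=C1C[C@]23C[C@H]1[C@@H](O[Si](C(C)C)(C(C)C)C(C)C)C[C@@H]2[C@H](O[Si](C)(C)C(C)(C)C)C[C@@H]3C(=O)OCC[Si](C)(C)C | intermediate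
21 | 10β-alcohol of 20 | C=C1C[C@]23C[C@H]1[C@@H](O[Si](C(C)C)(C(C)C)C(C)C)C[C@@H]2[C@H](O)C[C@@H]3C(=O)OCC[Si](C)(C)C | intermediate
22 | 10-ketone (cyclopentanone ring B) | C=C1C[C@]23C[C@H]1[C@@H](O[Si](C(C)C)(C(C)C)C(C)C)C[C@@H]2C(=O)C[C@@H]3C(=O)OCC[Si](C)(C)C | intermediate
23 | C5=C10 enol triflate (triflate on C10) | C=C1C[C@]23C[C@H]1[C@@H](O[Si](C(C)C)(C(C)C)C(C)C)C[C@@H]2C(OS(=O)(=O)C(F)(F)F)=C[C@@H]3C(=O)OCC[Si](C)(C)C | intermediate
24 | (tributylstannyl)methanol | OC[Sn](CCCC)(CCCC)CCCC | starting material
25 | allylic alcohol: hydroxymethyl (C1) on C10 of the C5=C10 cyclopentene | C=C1C[C@]23C[C@H]1[C@@H](O[Si](C(C)C)(C(C)C)C(C)C)C[C@@H]2C(CO)=C[C@@H]3C(=O)OCC[Si](C)(C)C | intermediate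
26 | allylic bromide (C1 bromomethyl on C10) | C=C1C[C@]23C[C@H]1[C@@H](O[Si](C(C)C)(C(C)C)C(C)C)C[C@@H]2C(CBr)=C[C@@H]3C(=O)OCC[Si](C)(C)C | intermediate
27 | methyl 2-methyl-3-oxobutanoate | CC(=O)C(C)C(=O)OC | starting material
28 | sodium lithium dianion of 27 | [Na+].[Li+].[CH2-]C(=O)[C-](C)C(=O)OC | intermediate
29 | β-keto ester: C10–C1H2–C2H2–C3(=O)–C4H(CH3)–CO2CH3 chain on the C5=C10 alkene (C4 epimers) | C=C1C[C@]23C[C@H]1[C@@H](O[Si](C(C)C)(C(C)C)C(C)C)C[C@@H]2C(CCC(=O)C(C)C(=O)OC)=C[C@@H]3C(=O)OCC[Si](C)(C)C | intermediate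
30 | pentacyclic 3-oxo 19,10-lactone (10α-oxygen, 5β-H, 6β-ester), 12α-OTIPS, 2-(trimethylsilyl)ethyl 7-ester | C=C1C[C@]23C[C@H]1[C@@H](O[Si](C(C)C)(C(C)C)C(C)C)C[C@@H]2[C@]12OC(=O)[C@](C)(C(=O)CC1)[C@H]2[C@@H]3C(=O)OCC[Si](C)(C)C | intermediate
31 | trimethylsilyl enol ether of 30 (C2=C3) | C=C1C[C@]23C[C@H]1[C@@H](O[Si](C(C)C)(C(C)C)C(C)C)C[C@@H]2[C@]12OC(=O)[C@](C)(C(O[Si](C)(C)C)=CC1)[C@H]2[C@@H]3C(=O)OCC[Si](C)(C)C | intermediate
32 | 1-en-3-one of 30 | C=C1C[C@]23C[C@H]1[C@@H](O[Si](C(C)C)(C(C)C)C(C)C)C[C@@H]2[C@]12OC(=O)[C@](C)(C(=O)C=C1)[C@H]2[C@@H]3C(=O)OCC[Si](C)(C)C | intermediate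
33 | 1β-(pinacolboryl) 3-ketone | C=C1C[C@]23C[C@H]1[C@@H](O[Si](C(C)C)(C(C)C)C(C)C)C[C@@H]2[C@]12OC(=O)[C@](C)(C(=O)C[C@H]1B4OC(C)(C)C(C)(C)O4)[C@H]2[C@@H]3C(=O)OCC[Si](C)(C)C | intermediate
34 | 1β-hydroxy 3-ketone, 12α-OTIPS, 2-(trimethylsilyl)ethyl 7-ester | C=C1C[C@]23C[C@H]1[C@@H](O[Si](C(C)C)(C(C)C)C(C)C)C[C@@H]2[C@]12OC(=O)[C@](C)(C(=O)C[C@H]1O)[C@H]2[C@@H]3C(=O)OCC[Si](C)(C)C | intermediate
35 | CNP0259985.3: 1β,12α-dihydroxy-3-oxo 19,10-lactone 7-acid with 9α-H | C=C1C[C@]23C[C@H]1[C@@H](O)C[C@@H]2[C@]12OC(=O)[C@](C)(C(=O)C[C@H]1O)[C@H]2[C@@H]3C(=O)O | target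

**Step count**

Total steps: 24. Longest linear sequence: 24 steps (1 to 35); compounds 2, 4, 24 and 27 enter as purchased.

**Steps most likely to fail**

Step 21. After the 6-endo radical closure the C10 cation may lose a proton or take up acetate faster than the ester carbonyl closes the lactone. The C4 epimer with an equatorial ester cannot lactonise at all. The fallback separates carbon–carbon from carbon–oxygen bond formation and sets out from 29. Mn(OAc)3·2H2O together with Cu(OAc)2·H2O in AcOH would give the same radical closure, but divalent copper turns the C10 radical into an alkene, expected to be mainly the Δ1(10)-ene keto diester F1. Iodolactonisation of this alkene (I2, MeCN) through the C19 ester carbonyl would give the 1β-iodo 19,10-lactone F2, with iodine β and oxygen α by anti addition. DBU would then eliminate hydrogen iodide through the C3 enolate and give enone 32, where the route is rejoined; step 22 is then not needed.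

Step 10. The facial selectivity may be poor or reversed: hydride delivered from the C14 face (axial attack) gives the equatorial 12β-alcohol. The fallback uses inversion and sets out from 13. NaBH4 in MeOH at 0 °C would give the 12β-alcohol F3. Mitsunobu reaction (4-nitrobenzoic acid, PPh3, diisopropyl azodicarboxylate, toluene) would invert C12 to the 12α 4-nitrobenzoate F4. K2CO3 in MeOH would release the 12α-alcohol 14, where the route is rejoined.

Step 23. The alkoxide present during borylation may open the β-keto lactone (retro-Claisen), or the β-hydroxy ketone may lose water again during the perborate oxidation. The fallback sets out from 32. Nucleophilic (Weitz–Scheffer) epoxidation with t-BuOOH and DBU in CH2Cl2, again from the β face, would give the 1β,2β-epoxy ketone F5. Reductive opening of the C2–O bond with SmI2 in THF/MeOH at −90 °C would give the 1β-hydroxy ketone 34, where the route is rejoined.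

**Further compounds**

F1 | step 21 | Δ1(10)-ene keto diester (ring A closed, C4 methyl ester α-axial, 5β-H) | C=C1C[C@]23C[C@H]1[C@@H](O[Si](C(C)C)(C(C)C)C(C)C)C[C@@H]2C4=CCC(=O)[C@@](C)(C(=O)OC)[C@H]4[C@@H]3C(=O)OCC[Si](C)(C)C
F2 | step 21 | 1β-iodo 3-oxo 19,10-lactone | C=C1C[C@]23C[C@H]1[C@@H](O[Si](C(C)C)(C(C)C)C(C)C)C[C@@H]2[C@]12OC(=O)[C@](C)(C(=O)C[C@H]1I)[C@H]2[C@@H]3C(=O)OCC[Si](C)(C)C
F3 | step 10 | 12β-alcohol (C12 epimer of 14) | C=C1C[C@]23C[C@H]1[C@H](O)C[C@@H]2[C@H](O[Si](C)(C)C(C)(C)C)CCC34OCCO4
F4 | step 10 | 12α 4-nitrobenzoate | C=C1C[C@]23C[C@H]1[C@@H](OC(=O)c5ccc(cc5)[N+](=O)[O-])C[C@@H]2[C@H](O[Si](C)(C)C(C)(C)C)CCC34OCCO4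
F5 | step 23 | 1β,2β-epoxy 3-ketone | C=C1C[C@]23C[C@H]1[C@@H](O[Si](C(C)C)(C(C)C)C(C)C)C[C@@H]2[C@]12OC(=O)[C@](C)(C(=O)[C@H]4O[C@@H]14)[C@H]2[C@@H]3C(=O)OCC[Si](C)(C)C
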